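**Plan**

1. Numbering: lactone C1 (C=O), C2 (acyloxy), C5=C6 (Z), C7/C8 (diol), C9 (O‑carbon bearing propyl C10–C12); the same numbers are used for every intermediate.
2. Cuts, in order: the C2–O ester (side‑chain epoxy acid), the C2–OH bond, then the lactone C1–O bond with C1 re‑joined to C6, which turns the ten‑membered 5‑ynolide into a 2‑substituted 3‑triflyloxycyclohexenone; last C6–C7 (Sonogashira) and C7–O/C8–O (dihydroxylation).
3. Enabling feature: C1–C6 of the lactone are the six ring carbons of cyclohexane‑1,3‑dione (C1 and C5 the carbonyl carbons, C6 between them), and the C9 oxygen can reach the C1 ketone through a six‑membered hemiketal ring (O, C9, C8, C7, C6, C1) that shares the C1–C6 bond with the carbocycle.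
4. Forward: the carbocycle is bought, the C7–C12 chain is joined at C6, the dioxolane is closed on C7/C8, the hemiketal ring forms and the shared bond breaks to give the ten‑membered ring with the C5≡C6 alkyne; then acetonide to silyl ethers, C2 hydroxylation, Z‑alkene, acylation, desilylation.
5. Stereochemistry: C9 from Sharpless epoxidation of (E)‑hex‑2‑en‑1‑ol (D‑tartrate), kept through an alkynol; C7 and C8 from syn‑dihydroxylation of a Z‑alkene anti to the C9 silyloxy group; C2 from outer‑face hydroxylation of the ring enolate; the epoxide from Sharpless epoxidation of crotyl alcohol (L‑tartrate); Z‑alkenes by Lindlar reduction, the E‑enoate by Wittig reaction.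

Key step: step 13

Remark: the precursor is reached by alkyne coupling and dihydroxylation, so that C9 carries its triethylsilyl ether from the start and no exchange of protecting groups is needed before the fragmentation.

**Route**

Step 1
Reactants: 1 (E)-hex-2-en-1-ol
Product: 2 (2R,3R)-3-propyloxiranemethanol
Conditions: Ti(OiPr)4 (5 mol %), D-(−)-diisopropyl tartrate (6 mol %), t-BuOOH, 4 Å MS, CH2Cl2, −20 °C
Reagents that add atoms: tert-butyl hydroperoxide, CC(C)(C)OO
Why: Sharpless asymmetric epoxidation of a primary E-allylic alcohol, in which the D-(−)-tartrate ligand directs oxygen to the face that gives the (2R,3R) epoxide, whose C3 becomes C9 of the target.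

Step 2
Reactants: 2 (2R,3R)-3-propyloxiranemethanol
Product: 3 (2S,3R)-2-(chloromethyl)-3-propyloxirane
Conditions: PPh3, CCl4, NaHCO3, reflux
Reagents that add atoms: carbon tetrachloride, ClC(Cl)(Cl)Cl
Why: Appel chlorination of the primary alcohol runs under neutral conditions that leave the epoxide and both stereocentres untouched.

Step 3
Reactants: 3 (2S,3R)-2-(chloromethyl)-3-propyloxirane
Product: 4 (3R)-hex-1-yn-3-ol
Conditions: n-BuLi (3.1 equiv), THF, −40 °C; aq NH4Cl
Reagents that add atoms: none
Why: Base-induced double elimination of a 2,3-epoxy chloride (epoxide-opening elimination to the chlorovinyl alkoxide, then dehydrochlorination) is an established route to 1-alkyn-3-ols and never breaks the C–O bond of the carbinol carbon, so C9 keeps its R configuration.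

Step 4
Reactants: 4 (3R)-hex-1-yn-3-ol
Product: 5 triethyl{[(3R)-hex-1-yn-3-yl]oxy}silane
Conditions: Et3SiCl, imidazole, CH2Cl2, 0 → 23 °C
Reagents that add atoms: chlorotriethylsilane, CC[Si](Cl)(CC)CC
Why: Standard silylation of a secondary alcohol installs the fluoride-labile group that will later release the C9 alkoxide.

Step 5
Reactants: 6 cyclohexane-1,3-dione
Product: 7 3-(benzyloxy)cyclohex-2-en-1-one
Conditions: BnOH, TsOH·H2O (cat.), toluene, reflux, Dean–Stark
Reagents that add atoms: benzyl alcohol, OCc1ccccc1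
Why: Acid-catalysed condensation of the enolised dione with an alcohol under water removal gives the vinylogous ester, and benzyl is chosen so that the dione can later be freed by neutral hydrogenolysis.

Step 6
Reactants: 7 3-(benzyloxy)cyclohex-2-en-1-one
Product: 8 3-(benzyloxy)-2-iodocyclohex-2-en-1-one
Conditions: NIS, MeCN, 23 °C, dark
Reagents that add atoms: N-iodosuccinimide, O=C1CCC(=O)N1I
Why: The α-carbon of a vinylogous ester is an enol-ether-type nucleophile and undergoes electrophilic α-iodination.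

Step 7
Reactants: 5 triethyl{[(3R)-hex-1-yn-3-yl]oxy}silane; 8 3-(benzyloxy)-2-iodocyclohex-2-en-1-one
Product: 9 3-(benzyloxy)-2-[(3R)-3-(triethylsilyloxy)hex-1-yn-1-yl]cyclohex-2-en-1-one
Conditions: PdCl2(PPh3)2 (5 mol %), CuI (10 mol %), Et3N, THF, 23 → 45 °C
Reagents that add atoms: none
Why: Sonogashira coupling of a terminal alkyne with an α-iodo enone, a reactive alkenyl iodide, forms the C6–C7 bond under conditions to which the silyl ether and the vinylogous ester are inert.

Step 8
Reactants: 9 3-(benzyloxy)-2-[(3R)-3-(triethylsilyloxy)hex-1-yn-1-yl]cyclohex-2-en-1-one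
Product: 10 3-(benzyloxy)-2-[(1Z,3R)-3-(triethylsilyloxy)hex-1-en-1-yl]cyclohex-2-en-1-one
Conditions: H2 (1 atm), Pd/CaCO3 poisoned with Pb(OAc)2, quinoline, EtOAc, 23 °C
Reagents that add atoms: none
Why: Lindlar semi-hydrogenation delivers both hydrogens to one face of the alkyne and should give the Z-alkene without cleaving the benzyl vinylogous ester on the poisoned catalyst.

Step 9
Reactants: 10 3-(benzyloxy)-2-[(1Z,3R)-3-(triethylsilyloxy)hex-1-en-1-yl]cyclohex-2-en-1-one
Product: 11 3-(benzyloxy)-2-[(1S,2S,3R)-1,2-dihydroxy-3-(triethylsilyloxy)hexyl]cyclohex-2-en-1-one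
Conditions: OsO4 (3 mol %), NMO, acetone/H2O, 0 → 23 °C; aq Na2SO3
Reagents that add atoms: osmium tetroxide (catalytic oxygen carrier), O=[Os](=O)(=O)=O; N-methylmorpholine N-oxide, C[N+]1([O-])CCOCC1; water, O
Why: Upjohn dihydroxylation adds both hydroxyls syn to the disubstituted Z-alkene (C7/C8 erythro) while allylic 1,3-strain holds the C9–H in the alkene plane, so osmium should attack the face opposite the C9 silyloxy group (the usual anti preference of allylic ethers) and set the 8,9-erythro, (7S,8S) diol; the tetrasubstituted push–pull alkene is unreactive.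

Step 10
Reactants: 11 3-(benzyloxy)-2-[(1S,2S,3R)-1,2-dihydroxy-3-(triethylsilyloxy)hexyl]cyclohex-2-en-1-one
Product: 12 3-(benzyloxy)-2-{(4S,5S)-2,2-dimethyl-5-[(1R)-1-(triethylsilyloxy)butyl]-1,3-dioxolan-4-yl}cyclohex-2-en-1-one
Conditions: 2-methoxypropene, PPTS (cat.), CH2Cl2, 0 °C; Et3N quench
Reagents that add atoms: 2-methoxypropene, COC(C)=C
Why: Acid-catalysed ketalisation of the 1,2-diol with an enol ether is fast at 0 °C under PPTS, mild enough for the secondary triethylsilyl ether and the vinylogous ester, and gives the cis-dioxolane that cannot migrate to a neighbouring alkoxide.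

Step 11
Reactants: 12 3-(benzyloxy)-2-{(4S,5S)-2,2-dimethyl-5-[(1R)-1-(triethylsilyloxy)butyl]-1,3-dioxolan-4-yl}cyclohex-2-en-1-one
Product: 13 2-{(4S,5S)-2,2-dimethyl-5-[(1R)-1-(triethylsilyloxy)butyl]-1,3-dioxolan-4-yl}cyclohexane-1,3-dione (enol form)
Conditions: H2 (1 atm), 10% Pd/C, EtOAc, 23 °C; used directly
Reagents that add atoms: none
Why: Hydrogenolysis of the O–benzyl bond of the vinylogous ester (the vinylogue of a benzyl ester) frees the 1,3-dione under neutral conditions that spare the silyl ether and the acetonide.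

Step 12
Reactants: 13 2-{(4S,5S)-2,2-dimethyl-5-[(1R)-1-(triethylsilyloxy)butyl]-1,3-dioxolan-4-yl}cyclohexane-1,3-dione
Product: 14 2-{(4S,5S)-2,2-dimethyl-5-[(1R)-1-(triethylsilyloxy)butyl]-1,3-dioxolan-4-yl}-3-oxocyclohex-1-en-1-yl trifluoromethanesulfonate
Conditions: Tf2O, pyridine, CH2Cl2, −78 → 0 °C
Reagents that add atoms: trifluoromethanesulfonic anhydride, O=S(=O)(OS(=O)(=O)C(F)(F)F)C(F)(F)F
Why: O-Sulfonylation of the enolised 1,3-dione gives the vinylogous acyl triflate, and because the unsubstituted ring makes both carbonyl groups lead to the same compound there is no regiochemical question.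

Step 13
Reactants: 14 2-{(4S,5S)-2,2-dimethyl-5-[(1R)-1-(triethylsilyloxy)butyl]-1,3-dioxolan-4-yl}-3-oxocyclohex-1-en-1-yl trifluoromethanesulfonate
Product: 17 (7S,8R,9R)-7,8-(isopropylidenedioxy)dodec-5-yn-9-olide, via C9 alkoxide 15 (not isolated), via bicyclic hemiketal alkoxide 16 (not isolated)
Conditions: (Me2N)3S+ Me3SiF2− (TASF, 1.2 equiv), THF/DMF, −40 → 23 °C, then 45 °C
Reagents that add atoms: none
Why: Proposed new method: fluoride strips the triethylsilyl group, the C9 alkoxide adds to the C1 ketone, and the resulting hemiketal alkoxide pushes out triflate by breaking the C1–C6 σ bond, which lies anti-periplanar to the C5–O bond across the enol triflate double bond, so the C5≡C6 alkyne and the lactone carbonyl form in one event. The closest known reaction type is the addition/fragmentation of vinylogous acyl triflates triggered by external carbon, hydride or nitrogen nucleophiles, which has also been used to open bicyclic substrates to medium-ring cycloalkynes; an internal oxygen nucleophile that ends as a lactone oxygen has not been shown. The only ring that closes is the transient tetrahydropyran hemiketal (6-exo-trig onto the C=O), and the ten-membered ring then arises by cleavage of the bond shared by the two rings, not by end-to-end closure. No stereocentre is created: C7, C8 and C9 are carried through and the hemiketal centre disappears. The step needs addition at C1 and not 6-endo addition–elimination at C5, and the substrate favours this because allylic strain with the bulky triflate turns the C7–H toward C5 and swings the C8–C9–O arm over the C1 carbonyl, ketone addition is fast and reversible while warming commits the hemiketal to irreversible fragmentation, and the acetonide cannot migrate to the alkoxide as a silyl ether could.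

Step 14
Reactants: 17 (7S,8R,9R)-7,8-(isopropylidenedioxy)dodec-5-yn-9-olide
Product: 18 (7S,8S,9R)-7,8-dihydroxydodec-5-yn-9-olide
Conditions: CF3CO2H/H2O/THF (1:1:4), 0 → 23 °C
Reagents that add atoms: none
Why: Acid-catalysed hydrolysis of the isopropylidene ketal is done here, where only a lactone and an alkyne are present, because the vinyl epoxide of the final product would not tolerate it.

Step 15
Reactants: 18 (7S,8S,9R)-7,8-dihydroxydodec-5-yn-9-olide
Product: 19 (7S,8R,9R)-7,8-bis(triethylsilyloxy)dodec-5-yn-9-olide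
Conditions: Et3SiOTf, 2,6-lutidine, CH2Cl2, −78 → 0 °C
Reagents that add atoms: triethylsilyl trifluoromethanesulfonate, CC[Si](CC)(CC)OS(=O)(=O)C(F)(F)F
Why: Silylation of both secondary hydroxyls with a silyl triflate and a hindered base gives ethers that survive enolate chemistry and can be removed at the end with buffered fluoride.

Step 16
Reactants: 19 (7S,8R,9R)-7,8-bis(triethylsilyloxy)dodec-5-yn-9-olide
Product: 21 (2S,7S,8R,9R)-2-hydroxy-7,8-bis(triethylsilyloxy)dodec-5-yn-9-olide, via potassium enolate 20 (not isolated)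
Conditions: KN(SiMe3)2, THF, −78 °C; then (+)-(camphorsulfonyl)oxaziridine, −78 → −40 °C; aq NH4Cl
Reagents that add atoms: (+)-(camphorsulfonyl)oxaziridine, CC1(C)[C@@H]2CC[C@]13CS(=O)(=O)N4O[C@@]34C2
Why: Davis-type hydroxylation of the lactone enolate with a sulfonyloxaziridine places oxygen at C2, and the ring-constrained cis enolate in the s-trans lactone conformer should be attacked on its outer face (the face of the C9 propyl group, away from the transannular chain), which corresponds to the (2S) alcohol; the camphor-derived oxidant is used because its ketimine by-product does not add to the enolate.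

Step 17
Reactants: 21 (2S,7S,8R,9R)-2-hydroxy-7,8-bis(triethylsilyloxy)dodec-5-yn-9-olide
Product: 22 (2S,5Z,7S,8R,9R)-2-hydroxy-7,8-bis(triethylsilyloxy)dodec-5-en-9-olide
Conditions: H2 (1 atm), Pd/CaCO3 poisoned with Pb(OAc)2, quinoline, EtOAc, 23 °C
Reagents that add atoms: none
Why: Lindlar semi-hydrogenation of the ring alkyne can only give the Z-alkene by syn delivery of hydrogen, and it is run before the side chain is attached so that the vinyl epoxide never meets palladium and hydrogen.

Step 18
Reactants: 23 (E)-but-2-en-1-ol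
Product: 24 (2S,3S)-3-methyloxiranemethanol
Conditions: Ti(OiPr)4 (5 mol %), L-(+)-diisopropyl tartrate (6 mol %), t-BuOOH, 4 Å MS, CH2Cl2, −20 °C; non-aqueous work-up
Reagents that add atoms: tert-butyl hydroperoxide, CC(C)(C)OO
Why: Sharpless asymmetric epoxidation with the L-(+)-tartrate gives the (2S,3S) epoxy alcohol and so fixes both epoxide stereocentres of the side chain.

Step 19
Reactants: 24 (2S,3S)-3-methyloxiranemethanol
Product: 26 methyl (2E)-3-[(2S,3S)-3-methyloxiran-2-yl]prop-2-enoate, via epoxy aldehyde 25 (not isolated)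
Conditions: PhI(OAc)2, TEMPO (10 mol %), CH2Cl2, 23 °C; then Ph3P=CHCO2Me, 0 → 23 °C
Reagents that add atoms: methyl (triphenylphosphoranylidene)acetate, COC(=O)C=P(c1ccccc1)(c1ccccc1)c1ccccc1
Why: Nitroxyl-catalysed oxidation gives the volatile epoxy aldehyde, which is trapped in the same flask by the stabilised ylide in an E-selective Wittig reaction, and neither event touches the epoxide stereocentres.

Step 20
Reactants: 26 methyl (2E)-3-[(2S,3S)-3-methyloxiran-2-yl]prop-2-enoate
Product: 27 (2E)-3-[(2S,3S)-3-methyloxiran-2-yl]prop-2-enoic acid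
Conditions: LiOH·H2O, THF/H2O, 0 °C; cold 0.5 M HCl to pH 4
Reagents that add atoms: lithium hydroxide, [Li+].[OH-]
Why: Saponification of the methyl ester at 0 °C is tolerated by a trans-disubstituted epoxide, and acidification is stopped at pH 4 to avoid acid-promoted opening.

Step 21
Reactants: 22 (2S,5Z,7S,8R,9R)-2-hydroxy-7,8-bis(triethylsilyloxy)dodec-5-en-9-olide; 27 (2E)-3-[(2S,3S)-3-methyloxiran-2-yl]prop-2-enoic acid
Product: 28 (2S,5Z,7S,8R,9R)-2-{(2E)-3-[(2S,3S)-3-methyloxiran-2-yl]prop-2-enoyloxy}-7,8-bis(triethylsilyloxy)dodec-5-en-9-olide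
Conditions: EDC·HCl, DMAP (0.2 equiv), CH2Cl2, 0 → 23 °C
Reagents that add atoms: none
Why: Steglich esterification acylates the only free hydroxyl with retention at C2 under cold, nearly neutral conditions that should spare the epoxide and the α-stereocentre.

Step 22
Reactants: 28 (2S,5Z,7S,8R,9R)-2-{(2E)-3-[(2S,3S)-3-methyloxiran-2-yl]prop-2-enoyloxy}-7,8-bis(triethylsilyloxy)dodec-5-en-9-olide
Product: 29 (2S,5Z,7S,8S,9R)-7,8-dihydroxy-2-{(2E)-3-[(2S,3S)-3-methyloxiran-2-yl]prop-2-enoyloxy}dodec-5-en-9-olide (CNP0590330.3)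
Conditions: HF·pyridine, pyridine, THF, 0 °C
Reagents that add atoms: none
Why: Fluoride cleavage of the two triethylsilyl ethers with pyridine-buffered HF·pyridine at 0 °C is mild enough for the vinyl epoxide, the enoate and the lactone and should release the target.

**Compound list**

1 | (E)-hex-2-en-1-ol | CCC/C=C/CO | starting material
2 | (2R,3R)-3-propyloxiranemethanol | OC[C@H]1O[C@@H]1CCC | intermediate
3 | (2S,3R)-2-(chloromethyl)-3-propyloxirane | ClC[C@H]1O[C@@H]1CCC | intermediate
4 | (3R)-hex-1-yn-3-ol | CCC[C@@H](O)C#C | intermediate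
5 | triethyl{[(3R)-hex-1-yn-3-yl]oxy}silane | CCC[C@@H](O[Si](CC)(CC)CC)C#C | intermediate
6 | cyclohexane-1,3-dione | O=C1CCCC(=O)C1 | starting material
7 | 3-(benzyloxy)cyclohex-2-en-1-one | O=C1C=C(OCc2ccccc2)CCC1 | intermediate
8 | 3-(benzyloxy)-2-iodocyclohex-2-en-1-one | O=C1CCCC(OCc2ccccc2)=C1I | intermediate
9 | 3-(benzyloxy)-2-[(3R)-3-(triethylsilyloxy)hex-1-yn-1-yl]cyclohex-2-en-1-one | CCC[C@@H](O[Si](CC)(CC)CC)C#CC1=C(OCc2ccccc2)CCCC1=O | intermediate
10 | 3-(benzyloxy)-2-[(1Z,3R)-3-(triethylsilyloxy)hex-1-en-1-yl]cyclohex-2-en-1-one | CCC[C@@H](O[Si](CC)(CC)CC)/C=C\C1=C(OCc2ccccc2)CCCC1=O | intermediate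
11 | 3-(benzyloxy)-2-[(1S,2S,3R)-1,2-dihydroxy-3-(triethylsilyloxy)hexyl]cyclohex-2-en-1-one | CCC[C@@H](O[Si](CC)(CC)CC)[C@@H](O)[C@@H](O)C1=C(OCc2ccccc2)CCCC1=O | intermediate
12 | 3-(benzyloxy)-2-{(4S,5S)-2,2-dimethyl-5-[(1R)-1-(triethylsilyloxy)butyl]-1,3-dioxolan-4-yl}cyclohex-2-en-1-one | CCC[C@@H](O[Si](CC)(CC)CC)[C@H]1OC(C)(C)O[C@H]1C2=C(OCc3ccccc3)CCCC2=O | intermediate
13 | 2-{(4S,5S)-2,2-dimethyl-5-[(1R)-1-(triethylsilyloxy)butyl]-1,3-dioxolan-4-yl}cyclohexane-1,3-dione (enol form) | CCC[C@@H](O[Si](CC)(CC)CC)[C@H]1OC(C)(C)O[C@H]1C2=C(O)CCCC2=O | intermediate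
14 | 2-{(4S,5S)-2,2-dimethyl-5-[(1R)-1-(triethylsilyloxy)butyl]-1,3-dioxolan-4-yl}-3-oxocyclohex-1-en-1-yl trifluoromethanesulfonate (C7/C8 acetonide, C9 triethylsilyl ether) | CCC[C@@H](O[Si](CC)(CC)CC)[C@H]1OC(C)(C)O[C@H]1C2=C(OS(=O)(=O)C(F)(F)F)CCCC2=O | intermediate
15 | C9 alkoxide of 14 after loss of the silyl group (tris(dimethylamino)sulfonium salt) | CCC[C@@H]([O-])[C@H]1OC(C)(C)O[C@H]1C2=C(OS(=O)(=O)C(F)(F)F)CCCC2=O.CN(C)[S+](N(C)C)N(C)C | intermediate (not isolated)
16 | bicyclic hemiketal alkoxide formed by addition of the C9 oxygen to C1 (either configuration at C1; tris(dimethylamino)sulfonium salt) | CCC[C@H]1OC2([O-])CCCC(OS(=O)(=O)C(F)(F)F)=C2[C@@H]2OC(C)(C)O[C@H]12.CN(C)[S+](N(C)C)N(C)C | intermediate (not isolated)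
17 | (7S,8R,9R)-7,8-(isopropylidenedioxy)dodec-5-yn-9-olide (ten-membered ynolide, cis-fused acetonide) | CCC[C@H]1OC(=O)CCCC#C[C@@H]2OC(C)(C)O[C@H]12 | intermediate
18 | (7S,8S,9R)-7,8-dihydroxydodec-5-yn-9-olide | CCC[C@H]1OC(=O)CCCC#C[C@H](O)[C@@H]1O | intermediate
19 | (7S,8R,9R)-7,8-bis(triethylsilyloxy)dodec-5-yn-9-olide | CCC[C@H]1OC(=O)CCCC#C[C@H](O[Si](CC)(CC)CC)[C@@H]1O[Si](CC)(CC)CC | intermediate
20 | potassium enolate (C1=C2, ring oxygen and C3 cis) of 19 | [K+].CCC[C@H]1O/C([O-])=C\CCC#C[C@H](O[Si](CC)(CC)CC)[C@@H]1O[Si](CC)(CC)CC | intermediate (not isolated)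
21 | (2S,7S,8R,9R)-2-hydroxy-7,8-bis(triethylsilyloxy)dodec-5-yn-9-olide | CCC[C@H]1OC(=O)[C@@H](O)CCC#C[C@H](O[Si](CC)(CC)CC)[C@@H]1O[Si](CC)(CC)CC | intermediate
22 | (2S,5Z,7S,8R,9R)-2-hydroxy-7,8-bis(triethylsilyloxy)dodec-5-en-9-olide | CCC[C@H]1OC(=O)[C@@H](O)CC/C=C\[C@H](O[Si](CC)(CC)CC)[C@@H]1O[Si](CC)(CC)CC | intermediate
23 | (E)-but-2-en-1-ol | C/C=C/CO | starting material
24 | (2S,3S)-3-methyloxiranemethanol | OC[C@@H]1O[C@H]1C | intermediate
25 | (2R,3S)-3-methyloxirane-2-carbaldehyde | O=C[C@@H]1O[C@H]1C | intermediate (not isolated)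
26 | methyl (2E)-3-[(2S,3S)-3-methyloxiran-2-yl]prop-2-enoate | COC(=O)/C=C/[C@@H]1O[C@H]1C | intermediate
27 | (2E)-3-[(2S,3S)-3-methyloxiran-2-yl]prop-2-enoic acid | OC(=O)/C=C/[C@@H]1O[C@H]1C | intermediate
28 | (2S,5Z,7S,8R,9R)-2-{(2E)-3-[(2S,3S)-3-methyloxiran-2-yl]prop-2-enoyloxy}-7,8-bis(triethylsilyloxy)dodec-5-en-9-olide | CCC[C@H]1OC(=O)[C@@H](OC(=O)/C=C/[C@@H]2O[C@H]2C)CC/C=C\[C@H](O[Si](CC)(CC)CC)[C@@H]1O[Si](CC)(CC)CC | intermediate
29 | (2S,5Z,7S,8S,9R)-7,8-dihydroxy-2-{(2E)-3-[(2S,3S)-3-methyloxiran-2-yl]prop-2-enoyloxy}dodec-5-en-9-olide (CNP0590330.3) | CCC[C@H]1OC(=O)[C@@H](OC(=O)/C=C/[C@@H]2O[C@H]2C)CC/C=C\[C@H](O)[C@@H]1O | target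

**Step count and risks**

Total: 22 steps. Longest linear sequence: 17 steps (steps 1–4, 7–17, 21, 22).

Steps most likely to fail:

Step 13. The freed alkoxide may close onto C5 with loss of triflate (6-endo addition–elimination to a bicyclic vinylogous ester), or fluoride may attack the triflate before the hemiketal fragments. The fallback opens the ring with an external nucleophile, which is known chemistry, and closes the lactone conventionally. Setting out from 14, LiBHEt3 (THF, −78 → 60 °C) adds hydride to the ketone, the alkoxide fragments, and the aldehyde so formed is reduced in the same flask to the acyclic alkynol (7S,8S,9R)-7,8-(isopropylidenedioxy)-9-(triethylsilyloxy)dodec-5-yn-1-ol F1. Oxidation with TEMPO and PhI(OAc)2 in aqueous MeCN would give (7S,8S,9R)-7,8-(isopropylidenedioxy)-9-(triethylsilyloxy)dodec-5-ynoic acid F2. HF·pyridine/pyridine would then remove the silyl ether to give the seco acid (7S,8R,9R)-9-hydroxy-7,8-(isopropylidenedioxy)dodec-5-ynoic acid F3. Yamaguchi macrolactonisation (2,4,6-trichlorobenzoyl chloride, Et3N, then DMAP, toluene, high dilution) forms the C9–O acyl bond with retention and comes back to the route at 17.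

Step 16. Facial selectivity in the enolate oxidation may be poor or reversed, since it rests on the conformation of a ten-membered ring. The fallback uses the other epimer instead of fighting it. From 19 the same hydroxylation would give (2R,7S,8R,9R)-2-hydroxy-7,8-bis(triethylsilyloxy)dodec-5-yn-9-olide F4. Lindlar reduction would give (2R,5Z,7S,8R,9R)-2-hydroxy-7,8-bis(triethylsilyloxy)dodec-5-en-9-olide F5. Mitsunobu esterification with acid 27 (PPh3, DIAD, toluene, 0 °C) then attaches the side chain with inversion at C2 and comes back to the route at 28.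

Step 21. Activation of the epoxy acid may lead to γ-deprotonation with opening of the epoxide, and a slow acylation of the hindered α-hydroxy lactone may erode the C2 configuration. The fallback builds the enoate double bond on the lactone. From 22, diethylphosphonoacetic acid, EDC·HCl and DMAP would give (2S,5Z,7S,8R,9R)-2-[(diethoxyphosphoryl)acetoxy]-7,8-bis(triethylsilyloxy)dodec-5-en-9-olide F6. A Horner–Wadsworth–Emmons reaction under Masamune–Roush conditions (LiCl, iPr2NEt, MeCN) with epoxy aldehyde 25, freshly made from 24 as in step 19, then comes back to the route at 28.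

Further compounds
F1 | step 13 | (7S,8S,9R)-7,8-(isopropylidenedioxy)-9-(triethylsilyloxy)dodec-5-yn-1-ol | CCC[C@@H](O[Si](CC)(CC)CC)[C@H]1OC(C)(C)O[C@H]1C#CCCCCO
F2 | step 13 | (7S,8S,9R)-7,8-(isopropylidenedioxy)-9-(triethylsilyloxy)dodec-5-ynoic acid | CCC[C@@H](O[Si](CC)(CC)CC)[C@H]1OC(C)(C)O[C@H]1C#CCCCC(=O)O
F3 | step 13 | (7S,8R,9R)-9-hydroxy-7,8-(isopropylidenedioxy)dodec-5-ynoic acid | CCC[C@@H](O)[C@H]1OC(C)(C)O[C@H]1C#CCCCC(=O)O
F4 | step 16 | (2R,7S,8R,9R)-2-hydroxy-7,8-bis(triethylsilyloxy)dodec-5-yn-9-olide | CCC[C@H]1OC(=O)[C@H](O)CCC#C[C@H](O[Si](CC)(CC)CC)[C@@H]1O[Si](CC)(CC)CC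
F5 | step 16 | (2R,5Z,7S,8R,9R)-2-hydroxy-7,8-bis(triethylsilyloxy)dodec-5-en-9-olide | CCC[C@H]1OC(=O)[C@H](O)CC/C=C\[C@H](O[Si](CC)(CC)CC)[C@@H]1O[Si](CC)(CC)CC
F6 | step 21 | (2S,5Z,7S,8R,9R)-2-[(diethoxyphosphoryl)acetoxy]-7,8-bis(triethylsilyloxy)dodec-5-en-9-olide | CCC[C@H]1OC(=O)[C@@H](OC(=O)CP(=O)(OCC)OCC)CC/C=C\[C@H](O[Si](CC)(CC)CC)[C@@H]1O[Si](CC)(CC)CC
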